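- 4 questions stand on these flasks, and each turns on how much of the charged L has become Z by the end.

| flask | L | E | J | temperature | remark | time |
|---|---|---|---|---|---|---|
| violet | 19 mM | 95 mM | 0.095 mM | 81 °C | run made earlier |  |
| ochre | 19 mM | 95 mM | 0.14 mM | 95 °C | run made earlier |  |
| south | 19 mM | 95.0 mM | 0.19 mM | 100 °C |  | 12 h |
| west | 19 mM | 95.0 mM | 0.19 mM |  | at 75 °C until 2.5 h, from then on at 100 °C | 12 h |
| north-west | 19 mM | 95.0 mM | 0.19 mM | 75 °C |  | 12 h |

| run | time / h | Z / % | L / % |
|---|---|---|---|
| violet | 5.00 | 4.3 | 93.8 |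
| violet | 10.0 | 9.6 | 89.5 |
| violet | 15.0 | 13.7 | 84.4 |
| violet | 20.0 | 19.4 | 79.4 |
| violet | 25.0 | 24.6 | 75.9 |
| ochre | 0.833 | 3.4 | 96.0 |
| ochre | 1.33 | 5.6 | 93.0 |
| ochre | 2.50 | 11.1 | 88.0 |
| ochre | 5.00 | 22.6 | 76.6 |
| ochre | 10.0 | 42.5 | 58.2 |

(each reading ± 0.5 percentage points)

1. the flask that comes out highest in amount of Z, in percent of the L charged, or "all alike" when all lie within 1.5 percentage points (south / west / north-west / all alike)
2. Z at the end, in percent of the L charged, south
3. Z at the end, in percent of the L charged, west
4. Z at the end, in percent of the L charged, north-west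



- First ledger entry, the charge: E stands at 95.0 mM against 19 mM of L, so L is taken as the limiting reagent and the books are kept in L.
- Second entry, the catalyst: if each J held one L, that would tie up 1.00% of the charge in the new flasks, so this entry is small.
- Third entry, free L plus Z: the last readings together exceed the charge by 0.5 percentage points in violet and 0.7 points in ochre, beside a scatter of 0.5 points on each reading. The books therefore close about as well as the readings allow, and what L loses is entered as Z.
- The reckoning here goes to logarithms. The decade rate is the logarithm to base ten of [L] charged over [L] left, per hour. In ochre it reads 0.0232 h⁻¹ at 5.00 h and 0.0235 h⁻¹ at 10.0 h, so [L] is taken as falling pseudo-first-order.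
- Taking the rate as proportional to [J], which these runs do not test, and scaling both runs to 0.19 mM of J gives 0.00958 h⁻¹ for violet and 0.0319 h⁻¹ for ochre.
- A straight line of the logarithm of this rate against temperature, drawn through those two values, gives 0.00572 h⁻¹ at 75 °C. At 100 °C it gives 0.0490 h⁻¹, the hot decade rate, powers of ten of [L] lost per hour at 0.19 mM of J.
- Rate times hours gives the decades in each flask: 0.588 in south, 0.480 in west and 0.0687 in north-west. The cold stretch supplies hardly any of the west count.
- Closing the books, this reckoning enters Z at 74.2% in south, 66.9% in west and 14.6% in north-west, so it names south highest.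
- The forecast, which reads the runs as “close to zero order in L”, names south highest, with 83% in south, 73% in west and 14% in north-west. The two part in south and west, where the forecast stands higher than this reckoning.
- The flasks give 75.1% in south, 67.1% in west and 14.0% in north-west, so south comes out highest.

    D → X (k = 0.0120 s⁻¹, Ea = 95.0 kJ mol⁻¹)
    L + J ⇌ D (K = 2500 M⁻¹, k = 0.280 M⁻¹ s⁻¹, Ea = 77.0 kJ mol⁻¹, ΔH = −16.0 kJ mol⁻¹)
    G → Q (k = 0.0150 s⁻¹, Ea = 109 kJ mol⁻¹)
    E + X → G (k = 0.880 M⁻¹ s⁻¹, Ea = 74.0 kJ mol⁻¹)
    Q ⇌ J + Z (K = 0.0710 M, k = 0.0750 s⁻¹, Ea = 97.0 kJ mol⁻¹, ΔH = 5.00 kJ mol⁻¹)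
    (constants at 100 °C)

In west, free L goes from 96.7% at 2.50 h to 32.6% at 12.0 h, which reads as 0.0497 h⁻¹ on the hot stretch, beside the 0.0490 h⁻¹ carried. The neighbour is west charged with 0.076 mM of J. Scaled to that charge, the hot decade rate becomes 0.0196 h⁻¹ and the whole count becomes 0.192, which enters Z at 35.7%. That neighbour gives 33.7% of Z, with 66.2% of L still free.

The runs are calculated with made-up constants.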